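In a one-step world, starting material lost stands as intermediate, so I first read the sum of intermediate and target.

| setting | teal | violet | grey | blue | east | north-east | north | south-east |
|---|---|---|---|---|---|---|---|---|
| starting material | 0.20 M | 0.10 M | 0.15 M | 0.20 M | 0.20 M | 0.20 M | 0.20 M | 0.20 M |
| coupling partner | 0.30 M | 0.30 M | 0.30 M | 0.45 M | 0.300 M | 0.300 M | 0.300 M (fed, over 4.80 min) | 0.300 M |
| remark | run made earlier | run made earlier | run made earlier | run made earlier | a closed flask charged with all of it at once and left for 6.0 min | one stirred flow tank at steady state, fed with the mixture as stated, mean residence time 6.0 min | all but coupling partner at the start; coupling partner goes in evenly over 4.80 min, the run ends at 6.0 min | one stirred flow tank at steady state, fed with the mixture as stated, mean residence time 18.0 min |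
| time |  |  |  |  | 6.0 min |  | 6.0 min |  |

| run | time / min | intermediate / % | target / % |
|---|---|---|---|
| teal | 0.250 | 4 | 2 |
| teal | 0.500 | 7 | 0 |
| teal | 1.00 | 12 | 0 |
| teal | 2.00 | 19 | 3 |
| teal | 4.00 | 35 | 1 |
| violet | 1.33 | 16 | 1 |
| violet | 2.50 | 28 | 2 |
| violet | 4.00 | 33 | 4 |
| violet | 5.00 | 40 | 6 |
| violet | 6.00 | 43 | 8 |
| grey | 0.500 | 6 | 3 |
| grey | 0.833 | 13 | 1 |
| grey | 1.50 | 17 | 0 |
| grey | 3.00 | 31 | 2 |
| grey | 6.00 | 40 | 9 |
| blue | 1.33 | 23 | 2 |
| blue | 2.50 | 35 | 0 |
| blue | 4.00 | 42 | 2 |
| blue | 5.00 | 45 | 5 |
| blue | 6.00 | 52 | 8 |

(scatter of a reading: 1.5 percentage points)

- the stated concentrations are those of everything mixed, before any reaction; amounts are the same in each set-up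
- the feed brings no volume worth counting
- the earlier runs were made in a closed, stirred flask

* the set-up with the highest amount of intermediate at the outlet or at the end, in percent of the starting material put in ("none" if the first two lie within 2 percentage points) (east / north-east / north / south-east / none)
* amount of intermediate at the outlet or at the end, in percent of the starting material put in, east
* amount of intermediate at the outlet or at the end, in percent of the starting material put in, north-east
* amount of intermediate at the outlet or at the end, in percent of the starting material put in, north
* amount of intermediate at the outlet or at the end, in percent of the starting material put in, south-east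

The teal run has 36.0 % in that sum at 4.00 min. Taking [coupling partner] at its mean gives a coupling constant of 0.00704 M⁻¹ s⁻¹, a reading. The violet run, with less starting material, reads 0.00722 M⁻¹ s⁻¹.

The second process is the loss of intermediate to target. In the violet run, final target over the area under the intermediate curve reads 0.0500 min⁻¹.

I carry the race ratio, the pseudo-first-order half-life of starting material at charged [coupling partner] over the half-life of intermediate: 5.47 min over 13.9 min, or 0.394. At 1 the steps keep pace and, with [coupling partner] held constant, a closed flask crests at 36.8 % and a stirred tank at 25.0 %; that is my zero. At my ratio the same formulas give 54.6 % and 37.7 %, so the closed flask has the higher ceiling.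

Then come vessels. I give intermediate in a closed flask a mean age of half the time, and divide a tank's conversion by one plus loss constant times residence time. Evenly fed, the north flask has the partner time-integral of a closed flask run for 3.60 min, so I reckon it as that flask.

| Set-up | Main step / % | With loss / % |
|---|---|---|
| east | 46.4 % | 39.9 % |
| north-east | 36.5 % | 28.1 % |
| north | 33.0 % | 30.2 % |
| south-east | 58.3 % | 30.7 % |

So I put east first.

The forecast, “East is best”, gives 39.5 %, 28.6 %, 29.3 % and 31.4 % for east, north-east, north and south-east.

The flask gives east as best, with 39.5 %, 28.3 %, 31.5 % and 30.6 % in that order; my north figure lies 1.3 percentage points below.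

    intermediate → target (k = 6.70 × 10⁻⁴ s⁻¹)
    starting material + coupling partner → intermediate + by-product (k = 0.00840 M⁻¹ s⁻¹)
    2 coupling partner → self-condensation product (k = 0.00220 M⁻¹ s⁻¹)

In the east flask, starting material has a half-life of 4.6 min by the coupling step alone, about a quarter of the 17 min that intermediate has by its turning into target alone. With [coupling partner] held constant, my ratio of 0.394 puts the east crest at 12.1 min, later than 6.0 min and earlier than 60.0 min, and at that later time the east flask holds 13.6 %.

The readings are calculated with made-up constants; noise was put on by code.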